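**Remark on the chemistry:** the target has no stereogenic element, so only constitution has to be controlled. Compounds 1, 9, 10, 15, 16 and 20 are taken to be purchasable.

## Analysis of the target

CNP0018313.0 is a phlorethol-type pentamer, C30H22O15, in which five benzene rings (A to E, lettered from the 3,5-dihydroxyphenyl end) are joined in a chain by four diaryl ether oxygens, O1 (A–B), O2 (B–C), O3 (C–D) and O4 (D–E); in rings B to E, C1 is the carbon bonded to the oxygen that leads back towards ring A. There are no stereocentres, no configurational double bonds and no isolable axes, so nothing stereochemical has to be set or related. The eleven free phenolic hydroxyls make the compound electron-rich and sensitive to air, base and electrophiles, so they are carried as methyl ethers and released only in the last step under non-oxidising conditions. The difficulty lies in the four C–O–C bonds between electron-rich rings that carry no activating group: each ether oxygen has on one side a carbon flanked by two oxygenated carbons (B-C1, C-C1, D-C1, E-C1), the poorest electrophilic partners for catalysed etherification. Rings B and D share one pattern (aryloxy on C1 and C6, hydroxyl on C2 and C4), and ring C is a 1,4-bis(aryloxy) unit, so like oxygens must also be told apart. The strategy rests on ring D, where O4 on C6 and O3 on C1 sit on neighbouring carbons, C2 next to C1 is oxygenated and so is C4. This array maps onto 3,5-dimethoxybenzyne: its two triple-bond carbons become C6 and C1, its flanking methoxy group C2–O and its remote one C4–O. One aryne operation can therefore place O4 as the nucleophile and an iodine on C1 as the placeholder for O3.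

## Retrosynthetic reasoning

**24 to 23.** The eleven O–CH3 bonds are cut last. Methyl ethers survive organolithium, copper, palladium, peracid and fluoride chemistry, and the diaryl ether bonds are inert to the Lewis-acid cleavage that removes them. The forward step has to cleave all eleven ethers without oxidising the product.

**23 to 14 and 22.** The O3–C1 bond of ring D is cut. This splits the chain into a three-ring and a two-ring half, so the route is convergent. It also places the coupling at the carbon where the key step leaves an iodine. The oxygen partner, the C4 hydroxyl of ring C in 22, has only hydrogens as neighbours, so crowding is confined to one partner. Cutting O3–C4 of ring C instead would demand a hindered ring D phenol and a ring C halide, an arrangement kept in reserve. The forward step is an Ullmann etherification of a doubly ortho-substituted aryl iodide.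

**14 to 8, 9 and 10.** Two adjacent bonds on ring D are cut at once, O4–C6 and C1–I. Aryne 12, released from 8, is the ring D synthon: 9, as its potassium salt 11, delivers O4 and ring E, and 10 delivers iodine. This avoids any metal-catalysed coupling at E-C1, whose oxygen is flanked by two methoxy groups. The forward reaction must add the aryloxide at the triple-bond carbon remote from the flanking methoxy group and must iodinate the resulting aryl anion 13 before it is protonated.

**8 to 1.** The silyl triflate is traced through carbamate 6 to carbamate 2 and phenol 1. The C–Si bond is made by directed ortho-metalation between the carbamate and a methoxy group, and the carbamate is then exchanged for triflate. Three steps of established chemistry lead to the key-step precursor.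

**22 to 21, then to 19 and 20.** The free C4 hydroxyl of ring C is traced to a C–Br bond, so that it stays masked as a halide through the assembly and needs no protecting group. The bond from O1 to C1 of ring A is then cut. Ring A arrives as boronic acid 20 in an oxidative copper coupling at room temperature. No low-valent metal is involved, so the bromide is left alone; the crowded oxygen of 19 is the nucleophile and the ring A carbon is unhindered. Silyl triflate 8 could deliver the same ring through aryne 12, but it is reserved for the key step, so the two halves stay independent and equal in length.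

**19 to 17, then to 15 and 16.** The C1–O bond of ring B is traced to a formyl group through oxidative aryl migration. That formyl group is what makes the O2–C6 bond of ring B easy to form, because it activates the neighbouring bromide of 16 towards copper. Phenol 15 supplies ring C, with O2 as the hindered nucleophile and bromine on C4. The forward coupling has to distinguish the activated bromide of 16 from the electron-rich bromide of 15.

## Alternatives that were turned down

Alternative 1: ring E built by Claisen annulation.
- Disconnection: the C2–C3 and C5–C6 bonds of ring E are cut. This leads to the malonate ether A2 (the A–D tetramer octamethyl ether whose D-C6 oxygen carries CH(CO2Me)2) and dimethyl 3-oxopentanedioate A3.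
- Forward key step: an alkoxide-mediated double Claisen condensation acylates each methylene of A3 with one ester of A2. Enolisation gives A1, with ring E as a phloroglucinol diester.
- For it: it is the only plan that never forms an aryl–oxygen bond at E-C1, and the three hydroxyls of ring E arrive free.
- Against it: A2 presupposes the whole A–D tetramer with one differentiated ring D hydroxyl, so three hindered ether bonds remain, among them the vicinal pair on ring D. The α-aryloxy malonate C–H is the most acidic site, and its enolate deactivates both esters towards acylation. Two chelated esters must afterwards be hydrolysed and decarboxylated. The least certain step falls on the most advanced intermediate.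
- Comparison: on the O4–C1 bond of ring E this alternative is at least as strong. The chosen strategy answers that the crowded partner is the nucleophile and the electrophile is an unhindered triple bond. It also installs the handle for O3 in the same step and keeps the route convergent.

Alternative 2: ruthenium-activated ring C as a double SNAr linchpin.
- Disconnection: both C–O bonds of ring C (O2–C1 and O3–C4) are cut. Ring C becomes the cationic dichloroarene complex A5, and the partners are the D–E phenol A6 and the A–B phenol A7.
- Forward key step: in one pot, the phenoxide of A6 displaces the unhindered C4 chloride and the phenoxide of A7 displaces the C1 chloride, giving complex A4. Photolytic decomplexation would release 23.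
- For it: it is the most convergent plan (two rings, one ring, two rings). SNAr on cationic cyclopentadienylruthenium arene complexes is mild and well established for hindered diaryl ethers, and the metal overrides the electron richness of ring C.
- Against it: ruthenium is used stoichiometrically, with complexation and decomplexation steps. The order of the two displacements rests on sterics alone, and the second is slowed by the first aryloxy donor. The metal may migrate to other electron-rich rings. A6 still contains the vicinal O4/O3 pattern of ring D, so that problem is moved, not solved.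
- Comparison: this alternative is stronger in convergence and in the mildness of the ring C couplings. The chosen strategy needs no stoichiometric transition metal, has fewer operations, and constructs the ring D pattern that A6 would still require.

Alternative 3: para oxygens of rings B and D by C–H borylation.
- Disconnection: the C4–O bonds of rings B and D are cut, leading to A9, in which rings B and D are 1,2,3-trioxygenated.
- Forward key step: iridium-catalysed borylation with a diboron reagent, then peroxide oxidation in the same pot, gives A8. The two C4–H bonds are the only aromatic C–H bonds in A9 without an ortho substituent.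
- For it: sterically governed borylation is highly predictable, and rings B and D simplify to cheaper trioxygenated units.
- Against it: the step forms no skeletal bond. All four ether links, including the vicinal diaryloxy pairs on rings B and D, must already be in place. Both borylations must go to completion on an electron-rich substrate in which C–H bonds next to a small methoxy group are not fully protected, and the sequence adds steps at the end.
- Comparison: taken alone, its key step is probably more reliable than the three-component aryne coupling. It leaves the real difficulty untouched, whereas the chosen key step forms a hindered ether bond and prepares the next one.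

Key step: step 4

## Route

Step 1
Reactants: 1 3,5-dimethoxyphenol
Product: 2 3,5-dimethoxyphenyl N-isopropylcarbamate
Conditions: i-PrNCO, Et3N (cat.), CH2Cl2, rt
Reagents that add atoms: isopropyl isocyanate, CC(C)N=C=O
Why: Amine-catalysed addition of the phenol O–H across the isocyanate (carbamoylation); the N–H carbamate is chosen because it directs metalation after N-silylation and is later removed by mild E1cB fragmentation.

Step 2
Reactants: 2 3,5-dimethoxyphenyl N-isopropylcarbamate
Product: 6 3,5-dimethoxy-2-(trimethylsilyl)phenyl N-isopropylcarbamate, via N-silyl carbamate 3 (not isolated), via ortho-lithiated carbamate 4 (not isolated), via N-silyl arylsilane carbamate 5 (not isolated)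
Conditions: TBSOTf, TMEDA, Et2O, 0 °C → rt; n-BuLi, TMEDA, −78 °C; TMSCl, −78 °C → rt; dilute aq. NaHSO4, 0 °C, brief
Reagents that add atoms: chlorotrimethylsilane, C[Si](C)(C)Cl
Why: Directed ortho-metalation: after in situ N-silylation the O-carbamate is the strongest director and C2–H lies between it and a methoxy group (C2 and C6 are equivalent), so 4 forms there in preference to the site between the two weaker methoxy directors and is trapped by Me3SiCl; −78 °C suppresses the anionic ortho-Fries shift and the short mild acid wash removes only the N-silyl group.

Step 3
Reactants: 6 3,5-dimethoxy-2-(trimethylsilyl)phenyl N-isopropylcarbamate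
Product: 8 3,5-dimethoxy-2-(trimethylsilyl)phenyl trifluoromethanesulfonate, via silylphenol 7 (not isolated)
Conditions: Et2NH, DBU, MeCN, 40 °C; then PhNTf2, rt
Reagents that add atoms: N-phenylbis(trifluoromethanesulfonimide), O=S(=O)(N(c1ccccc1)S(=O)(=O)C(F)(F)F)C(F)(F)F
Why: DBU removes the carbamate N–H and the aryloxide is expelled (E1cB), the isocyanate being scavenged by diethylamine as a urea; the phenoxide of 7 is triflated in the same flask, so the acid-sensitive electron-rich silylphenol is never isolated.

Step 4
Reactants: 8 3,5-dimethoxy-2-(trimethylsilyl)phenyl trifluoromethanesulfonate; 9 2,4,6-trimethoxyphenol; 10 perfluorohexyl iodide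
Product: 14 2-iodo-1,5-dimethoxy-3-(2,4,6-trimethoxyphenoxy)benzene, via potassium phenoxide 11 (not isolated), via 3,5-dimethoxybenzyne 12 (not isolated), via arylpotassium 13 (not isolated)
Conditions: 9, KH, THF, 0 °C; then 10 (3 equiv), KF, 18-crown-6, slow addition of 8, THF, 0 °C → rt, dark
Reagents that add atoms: none
Why: Proposed new method: fluoride removes the silyl group of 8 (C1 bears OTf, C2 silicon, C3 and C5 methoxy) and triflate departs, giving aryne 12, whose strained bond is bent by the C3 methoxy group so that C1, the carbon meta to it, is the flatter and more electrophilic terminus; phenoxide 11 therefore bonds at C1 (the O4–C6 bond of ring D) and the charge of 13 develops at C2, next to the methoxy group, where it is inductively stabilised. Aryl anion 13 then takes iodine from 10 through a halogen-bonded, ate-like transition state (the C1–I bond of ring D), and the perfluorohexyl anion is lost irreversibly as perfluorohex-1-ene and fluoride. The closest known reaction types are the metal-free O-arylation of phenols by arynes from ortho-silylaryl triflates and the three-component aryne couplings in which the aryl anion formed from a heteroatom or carbon nucleophile is intercepted by an iodine donor such as a perfluoroalkyl iodide or an iodoalkyne; the pairing of an aryloxide with the iodine donor is the new element. No ring is closed and no stereocentre is formed. Regioselectivity is needed and is secured by the C3 methoxy group (the remote C5 methoxy exerts only a weak opposing inductive bias) and by the bulk of 11, which avoids the flanked carbon. Iodination must also outrun protonation, which is secured by a medium without acidic hydrogen (phenoxide preformed with KH so that only H2 leaves, THF in place of acetonitrile, no free phenol) and by an excess of 10. The doubly ortho-substituted oxygen of 11 is no handicap because the electrophile is an unhindered triple bond, and light is excluded to suppress electron transfer from 11 to 10.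

Step 5
Reactants: 15 4-bromo-2,6-dimethoxyphenol; 16 2-bromo-4,6-dimethoxybenzaldehyde
Product: 17 2-(4-bromo-2,6-dimethoxyphenoxy)-4,6-dimethoxybenzaldehyde
Conditions: CuI (10 mol%), picolinic acid (20 mol%), K3PO4, DMSO, 80 °C
Reagents that add atoms: none
Why: Ullmann-type diaryl ether synthesis: the bromide of 16 is activated and pre-coordinated to copper by the ortho formyl group, whereas the C–Br bond of 15 lies para to a phenoxide oxygen and is much less reactive, so cross-coupling should outpace self-condensation; the aldehyde has no enolisable hydrogen.

Step 6
Reactants: 17 2-(4-bromo-2,6-dimethoxyphenoxy)-4,6-dimethoxybenzaldehyde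
Product: 19 2-(4-bromo-2,6-dimethoxyphenoxy)-4,6-dimethoxyphenol, via aryl formate 18 (not isolated)
Conditions: mCPBA, NaHCO3, CH2Cl2, 0 °C → rt; then K2CO3, MeOH, 0 °C
Reagents that add atoms: 3-chloroperoxybenzoic acid, OOC(=O)c1cccc(Cl)c1
Why: Baeyer–Villiger oxidation (Dakin type): in the peracid adduct the electron-rich 2,4,6-trioxygenated aryl group migrates in preference to hydrogen, giving formate 18, which mild methanolysis cleaves; bromide, methyl ethers and the diaryl ether are inert to buffered peracid at this temperature.

Step 7
Reactants: 19 2-(4-bromo-2,6-dimethoxyphenoxy)-4,6-dimethoxyphenol; 20 (3,5-dimethoxyphenyl)boronic acid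
Product: 21 5-bromo-2-[2-(3,5-dimethoxyphenoxy)-3,5-dimethoxyphenoxy]-1,3-dimethoxybenzene
Conditions: Cu(OAc)2 (2 equiv), pyridine (5 equiv), 4 Å MS, CH2Cl2, rt, dry air
Reagents that add atoms: none
Why: Chan–Lam–Evans oxidative O-arylation: the aryl group of 20 is transferred from boron to the divalent copper phenoxide of 19, and after oxidation to trivalent copper the bond from O1 to C1 of ring A forms by reductive elimination at room temperature, a coupling that is documented for phenols with two ortho substituents. No low-valent metal is present, so the C–Br bond of ring C is untouched, and the molecular sieves suppress hydroxylation of the boronic acid by adventitious water.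

Step 8
Reactants: 21 5-bromo-2-[2-(3,5-dimethoxyphenoxy)-3,5-dimethoxyphenoxy]-1,3-dimethoxybenzene
Product: 22 4-[2-(3,5-dimethoxyphenoxy)-3,5-dimethoxyphenoxy]-3,5-dimethoxyphenol
Conditions: Pd2(dba)3 (2 mol%), 2-di-tert-butylphosphino-2',4',6'-triisopropylbiphenyl (8 mol%), KOH, 1,4-dioxane/H2O, 100 °C; then aq. HCl
Reagents that add atoms: potassium hydroxide, [K+].[OH-]
Why: Palladium-catalysed hydroxylation of an aryl bromide: zerovalent palladium inserts into the unhindered C–Br bond, hydroxide replaces bromide and the bulky biarylphosphine drives C–O reductive elimination; excess hydroxide outcompetes the product phenoxide, and aryl ethers are inert.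

Step 9
Reactants: 14 2-iodo-1,5-dimethoxy-3-(2,4,6-trimethoxyphenoxy)benzene; 22 4-[2-(3,5-dimethoxyphenoxy)-3,5-dimethoxyphenoxy]-3,5-dimethoxyphenol
Product: 23 2-{4-[2-(3,5-dimethoxyphenoxy)-3,5-dimethoxyphenoxy]-3,5-dimethoxyphenoxy}-1,5-dimethoxy-3-(2,4,6-trimethoxyphenoxy)benzene
Conditions: CuI (20 mol%), picolinic acid (40 mol%), K3PO4, DMSO, 100 °C
Reagents that add atoms: none
Why: Ullmann etherification with a copper picolinate catalyst suited to hindered partners: the unhindered, electron-rich phenoxide of 22 couples with iodide 14, whose C–I bond is flanked by methoxy and aryloxy; iodide is the most reactive halide towards monovalent copper, and neither partner carries another halide or free hydroxyl.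

Step 10
Reactants: 23 2-{4-[2-(3,5-dimethoxyphenoxy)-3,5-dimethoxyphenoxy]-3,5-dimethoxyphenoxy}-1,5-dimethoxy-3-(2,4,6-trimethoxyphenoxy)benzene
Product: 24 4-{4-[2-(3,5-dihydroxyphenoxy)-3,5-dihydroxyphenoxy]-3,5-dihydroxyphenoxy}-5-(2,4,6-trihydroxyphenoxy)benzene-1,3-diol (CNP0018313.0)
Conditions: BBr3 (excess), CH2Cl2, −78 °C → rt, Ar; then MeOH/H2O, 0 °C; degassed work-up
Reagents that add atoms: none
Why: Lewis-acid cleavage of aryl methyl ethers: BBr3 coordinates each methoxy oxygen and bromide removes the methyl group by SN2, while the diaryl ether bonds persist because neither of their carbons can accept bromide; hydrolysis of the aryl borates releases the eleven hydroxyls.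

## Compound list

1 | 3,5-dimethoxyphenol | COc1cc(O)cc(OC)c1 | starting material
2 | 3,5-dimethoxyphenyl N-isopropylcarbamate | COc1cc(OC)cc(OC(=O)NC(C)C)c1 | intermediate
3 | 3,5-dimethoxyphenyl N-(tert-butyldimethylsilyl)-N-isopropylcarbamate | COc1cc(OC)cc(OC(=O)N(C(C)C)[Si](C)(C)C(C)(C)C)c1 | intermediate
4 | [2-({(tert-butyldimethylsilyl)(isopropyl)carbamoyl}oxy)-4,6-dimethoxyphenyl]lithium | COc1cc(OC)c([Li])c(OC(=O)N(C(C)C)[Si](C)(C)C(C)(C)C)c1 | intermediate
5 | 3,5-dimethoxy-2-(trimethylsilyl)phenyl N-(tert-butyldimethylsilyl)-N-isopropylcarbamate | COc1cc(OC)c([Si](C)(C)C)c(OC(=O)N(C(C)C)[Si](C)(C)C(C)(C)C)c1 | intermediate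
6 | 3,5-dimethoxy-2-(trimethylsilyl)phenyl N-isopropylcarbamate | COc1cc(OC)c([Si](C)(C)C)c(OC(=O)NC(C)C)c1 | intermediate
7 | 3,5-dimethoxy-2-(trimethylsilyl)phenol | COc1cc(O)c([Si](C)(C)C)c(OC)c1 | intermediate
8 | 3,5-dimethoxy-2-(trimethylsilyl)phenyl trifluoromethanesulfonate | COc1cc(OC)c([Si](C)(C)C)c(OS(=O)(=O)C(F)(F)F)c1 | intermediate
9 | 2,4,6-trimethoxyphenol | COc1cc(OC)c(O)c(OC)c1 | starting material
10 | perfluorohexyl iodide (1-iodotridecafluorohexane) | FC(F)(F)C(F)(F)C(F)(F)C(F)(F)C(F)(F)C(F)(F)I | starting material
11 | potassium 2,4,6-trimethoxyphenoxide | [K+].[O-]c1c(OC)cc(OC)cc1OC | intermediate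
12 | 3,5-dimethoxybenzyne (1,2-didehydro-3,5-dimethoxybenzene) | COC1=CC(OC)=CC#C1 | intermediate
13 | [2,4-dimethoxy-6-(2,4,6-trimethoxyphenoxy)phenyl]potassium | COc1cc(OC)c([K])c(Oc2c(OC)cc(OC)cc2OC)c1 | intermediate
14 | 2-iodo-1,5-dimethoxy-3-(2,4,6-trimethoxyphenoxy)benzene (D–E iodide) | COc1cc(OC)c(I)c(Oc2c(OC)cc(OC)cc2OC)c1 | intermediate
15 | 4-bromo-2,6-dimethoxyphenol | COc1cc(Br)cc(OC)c1O | starting material
16 | 2-bromo-4,6-dimethoxybenzaldehyde | COc1cc(Br)c(C=O)c(OC)c1 | starting material
17 | 2-(4-bromo-2,6-dimethoxyphenoxy)-4,6-dimethoxybenzaldehyde | COc1cc(OC)c(C=O)c(Oc2c(OC)cc(Br)cc2OC)c1 | intermediate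
18 | 2-(4-bromo-2,6-dimethoxyphenoxy)-4,6-dimethoxyphenyl formate | COc1cc(OC)c(OC=O)c(Oc2c(OC)cc(Br)cc2OC)c1 | intermediate
19 | 2-(4-bromo-2,6-dimethoxyphenoxy)-4,6-dimethoxyphenol | COc1cc(OC)c(O)c(Oc2c(OC)cc(Br)cc2OC)c1 | intermediate
20 | (3,5-dimethoxyphenyl)boronic acid | COc1cc(OC)cc(B(O)O)c1 | starting material
21 | 5-bromo-2-[2-(3,5-dimethoxyphenoxy)-3,5-dimethoxyphenoxy]-1,3-dimethoxybenzene (A–B–C bromide) | COc1cc(OC)cc(Oc2c(OC)cc(OC)cc2Oc2c(OC)cc(Br)cc2OC)c1 | intermediate
22 | 4-[2-(3,5-dimethoxyphenoxy)-3,5-dimethoxyphenoxy]-3,5-dimethoxyphenol (A–B–C phenol) | COc1cc(OC)cc(Oc2c(OC)cc(OC)cc2Oc2c(OC)cc(O)cc2OC)c1 | intermediate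
23 | 2-{4-[2-(3,5-dimethoxyphenoxy)-3,5-dimethoxyphenoxy]-3,5-dimethoxyphenoxy}-1,5-dimethoxy-3-(2,4,6-trimethoxyphenoxy)benzene (undecamethyl ether of the target) | COc1cc(OC)cc(Oc2c(OC)cc(OC)cc2Oc2c(OC)cc(Oc3c(OC)cc(OC)cc3Oc3c(OC)cc(OC)cc3OC)cc2OC)c1 | intermediate
24 | 4-{4-[2-(3,5-dihydroxyphenoxy)-3,5-dihydroxyphenoxy]-3,5-dihydroxyphenoxy}-5-(2,4,6-trihydroxyphenoxy)benzene-1,3-diol (CNP0018313.0) | Oc1cc(O)cc(Oc2c(O)cc(O)cc2Oc2c(O)cc(Oc3c(O)cc(O)cc3Oc3c(O)cc(O)cc3O)cc2O)c1 | target

## Step count and least certain steps

Total step count: 10.
Longest linear sequence: 6 steps (steps 1, 2, 3, 4, 9, 10, from 1 to 24; the other branch, steps 5, 6, 7, 8, 9, 10, is equally long).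

**Step 4 (key step, proposed new method).**
- What may go wrong: protonation of aryl anion 13 may outrun iodine transfer, which would give the symmetrical, iodine-free diaryl ether. Electron transfer between 11 and 10 may consume both. The perfluorohexene released may take up phenoxide. The aryl anion may add to a second aryne.
- Why there is no simple rescue: metalation and iodination of the protonated ether is not regiochemically safe. One C–H of ring D and two of ring E lie between two methoxy groups and are better directed than the wanted site between aryloxy and methoxy.
- Fallback (known chemistry), from 9 and 16, returning at 23: 9 and 16 are coupled under the copper conditions of step 5 to give 2,4-dimethoxy-6-(2,4,6-trimethoxyphenoxy)benzaldehyde F1. Baeyer–Villiger oxidation as in step 6 gives 2,4-dimethoxy-6-(2,4,6-trimethoxyphenoxy)phenyl formate F2, which is methanolysed to 2,4-dimethoxy-6-(2,4,6-trimethoxyphenoxy)phenol F3. Ullmann coupling of the hindered phenol F3 with the unhindered bromide 21 (CuI, picolinic acid, K3PO4, DMSO, 100 °C) should give 23. Steps 8 and 9 are then not needed.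

**Step 9 (Ullmann coupling of the two halves).**
- What may go wrong: copper inserts slowly into the electron-rich, doubly ortho-substituted C–I bond of 14, so hydrodeiodination and oxidation of the phenoxide of 22 can compete.
- Fallback, from 14 and 21, returning at 23: the polarity of the junction is inverted. 14 is hydroxylated under the palladium conditions of step 8 to 2,4-dimethoxy-6-(2,4,6-trimethoxyphenoxy)phenol F4 (the same structure as F3). F4 is coupled with 21 by copper catalysis, so that the crowded partner becomes the nucleophile and the halide is unhindered.

**Step 7 (oxidative copper coupling for ring A).**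
- What may go wrong: oxidation of the very electron-rich, 2,4,6-trioxygenated phenol 19 by divalent copper and air (quinone formation, oxidative coupling) may outrun the slow O-arylation at the crowded hydroxyl, and the boronic acid may be lost by protodeboronation or homocoupling.
- Fallback, from 19 and 8, returning at 21: the ring A carbon is made the electrophile without any metal or oxidant. CsF in MeCN at rt releases aryne 12 from a second portion of 8; the phenoxide of 19 adds at the carbon remote from the flanking methoxy group and the aryl anion is protonated by the phenol or the solvent, which gives 21 directly. The C–Br bond is untouched and the crowded hydroxyl is no obstacle to the unhindered aryne; the price is three more steps in that branch for the preparation of 8.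

**Step 5 (chemoselective copper coupling).**
- What may go wrong: selectivity between the two C–Br bonds may be lost. Copper may insert into the ring C bromide of 15 or of 17, leading to oligomeric ethers.
- Fallback, from 16 and 20, returning at 22: ring C is carried as a chloride, which is inert to copper. 4-Chloro-2,6-dimethoxyphenol F5 (purchased) and 16 give 2-(4-chloro-2,6-dimethoxyphenoxy)-4,6-dimethoxybenzaldehyde F6. Baeyer–Villiger oxidation gives 2-(4-chloro-2,6-dimethoxyphenoxy)-4,6-dimethoxyphenyl formate F7, and methanolysis gives 2-(4-chloro-2,6-dimethoxyphenoxy)-4,6-dimethoxyphenol F8. Oxidative copper coupling with 20 as in step 7 gives 5-chloro-2-[2-(3,5-dimethoxyphenoxy)-3,5-dimethoxyphenoxy]-1,3-dimethoxybenzene F9. The palladium-catalysed hydroxylation of step 8, which also accepts aryl chlorides, then gives 22.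

**Step 10 (global demethylation).**
- What may go wrong: cleavage of eleven methyl ethers may be incomplete, and the free polyphenol may degrade oxidatively during isolation.
- Fallback, from 23, returning at 24: the crude product of the BBr3 reaction is acetylated (Ac2O, pyridine) to the undecaacetate of the target F10. F10 is stable and can be separated from partially methylated congeners on silica. Acidic methanolysis (HCl, MeOH, degassed) then releases 24 without exposing it to base.

## Further compounds

F1 | step 4 | 2,4-dimethoxy-6-(2,4,6-trimethoxyphenoxy)benzaldehyde | COc1cc(OC)c(C=O)c(Oc2c(OC)cc(OC)cc2OC)c1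
F2 | step 4 | 2,4-dimethoxy-6-(2,4,6-trimethoxyphenoxy)phenyl formate | COc1cc(OC)c(OC=O)c(Oc2c(OC)cc(OC)cc2OC)c1
F3 | step 4 | 2,4-dimethoxy-6-(2,4,6-trimethoxyphenoxy)phenol | COc1cc(OC)c(O)c(Oc2c(OC)cc(OC)cc2OC)c1
F4 | step 9 | 2,4-dimethoxy-6-(2,4,6-trimethoxyphenoxy)phenol | COc1cc(OC)c(O)c(Oc2c(OC)cc(OC)cc2OC)c1
F0 | step 7 | none | none
F5 | step 5 | 4-chloro-2,6-dimethoxyphenol | COc1cc(Cl)cc(OC)c1O
F6 | step 5 | 2-(4-chloro-2,6-dimethoxyphenoxy)-4,6-dimethoxybenzaldehyde | COc1cc(OC)c(C=O)c(Oc2c(OC)cc(Cl)cc2OC)c1
F7 | step 5 | 2-(4-chloro-2,6-dimethoxyphenoxy)-4,6-dimethoxyphenyl formate | COc1cc(OC)c(OC=O)c(Oc2c(OC)cc(Cl)cc2OC)c1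
F8 | step 5 | 2-(4-chloro-2,6-dimethoxyphenoxy)-4,6-dimethoxyphenol | COc1cc(OC)c(O)c(Oc2c(OC)cc(Cl)cc2OC)c1
F9 | step 5 | 5-chloro-2-[2-(3,5-dimethoxyphenoxy)-3,5-dimethoxyphenoxy]-1,3-dimethoxybenzene | COc1cc(OC)cc(Oc2c(OC)cc(OC)cc2Oc2c(OC)cc(Cl)cc2OC)c1
F10 | step 10 | undecaacetate of the target (all eleven hydroxyls as acetates) | CC(=O)Oc1cc(OC(C)=O)cc(Oc2c(OC(C)=O)cc(OC(C)=O)cc2Oc2c(OC(C)=O)cc(Oc3c(OC(C)=O)cc(OC(C)=O)cc3Oc3c(OC(C)=O)cc(OC(C)=O)cc3OC(C)=O)cc2OC(C)=O)c1
A1 | alternative 1 | A–D octamethyl ether carrying ring E as dimethyl 5-aryloxy-2,4,6-trihydroxybenzene-1,3-dicarboxylate | COc1cc(OC)cc(Oc2c(OC)cc(OC)cc2Oc2c(OC)cc(Oc3c(OC)cc(OC)cc3Oc3c(O)c(C(=O)OC)c(O)c(C(=O)OC)c3O)cc2OC)c1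
A2 | alternative 1 | dimethyl 2-(aryloxy)propanedioate of the A–D tetramer octamethyl ether (malonate on the C6 oxygen of ring D) | COc1cc(OC)cc(Oc2c(OC)cc(OC)cc2Oc2c(OC)cc(Oc3c(OC)cc(OC)cc3OC(C(=O)OC)C(=O)OC)cc2OC)c1
A3 | alternative 1 | dimethyl 3-oxopentanedioate | COC(=O)CC(=O)CC(=O)OC
A4 | alternative 2 | cyclopentadienylruthenium hexafluorophosphate complex of the undecamethyl pentamer, metal on ring C | COc1cc(OC)cc(Oc2c(OC)cc(OC)cc2Oc2c(OC)cc(Oc3c(OC)cc(OC)cc3Oc3c(OC)cc(OC)cc3OC)cc2OC)c1.[cH-]1cccc1.[Ru+2].F[P-](F)(F)(F)(F)F
A5 | alternative 2 | [CpRu(η6-2,5-dichloro-1,3-dimethoxybenzene)]PF6 | COc1cc(Cl)cc(OC)c1Cl.[cH-]1cccc1.[Ru+2].F[P-](F)(F)(F)(F)F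
A6 | alternative 2 | 2,4-dimethoxy-6-(2,4,6-trimethoxyphenoxy)phenol (D–E phenol) | COc1cc(OC)c(O)c(Oc2c(OC)cc(OC)cc2OC)c1
A7 | alternative 2 | 2-(3,5-dimethoxyphenoxy)-3,5-dimethoxyphenol (A–B phenol) | COc1cc(OC)cc(Oc2c(OC)cc(OC)cc2O)c1
A8 | alternative 3 | pentamer nonamethyl ether with free C4 hydroxyls on rings B and D | COc1cc(OC)cc(Oc2c(OC)cc(O)cc2Oc2c(OC)cc(Oc3c(OC)cc(O)cc3Oc3c(OC)cc(OC)cc3OC)cc2OC)c1
A9 | alternative 3 | pentamer nonamethyl ether lacking the C4 oxygens of rings B and D | COc1cc(OC)cc(Oc2c(OC)cccc2Oc2c(OC)cc(Oc3c(OC)cccc3Oc3c(OC)cc(OC)cc3OC)cc2OC)c1
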